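The runs were generated by integration for an exercise; scatter was added.

A small charge of Z, as in cedar, still leaves 70.6% of the Q at 8.00 h, while alder with its larger charge leaves 16.7% at 8.00 h, so I ask how much Q each portion takes.

| setting | cedar | alder | north-west | south-east | east | south | north-east |
|---|---|---|---|---|---|---|---|
| Q | 0.25 M | 0.25 M | 0.25 M | 0.25 M | 0.25 M | 0.25 M | 0.25 M |
| L | 0.025 M | 0.025 M | 0.0250 M | 0.0250 M | 0.0250 M | 0.0250 M | 0.0250 M |
| Z | 1.3 mM (in portions, 4) | 5.4 mM (in portions, 4) | 1.2 mM (in portions, 4) | 2.5 mM (in portions, 4) | 5.0 mM (in portions, 4) | 10 mM (in portions, 4) | 20 mM (in portions, 4) |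
| remark | run made earlier; portions every 3.0 h | run made earlier; portions every 3.0 h | the portions of Z follow each other after 3.0 h, the first at the start | the portions of Z follow each other after 3.0 h, the first at the start | the portions of Z follow each other after 3.0 h, the first at the start | the portions of Z follow each other after 3.0 h, the first at the start | the portions of Z follow each other after 3.0 h, the first at the start |
| time |  |  | 12 h | 12 h | 12 h | 12 h | 12 h |

| run | time / h | E / % | Q / % |
|---|---|---|---|
| cedar | 0.667 | 3.5 | 94.3 |
| cedar | 1.50 | 6.1 | 91.2 |
| cedar | 4.00 | 7.4 | 81.2 |
| cedar | 8.00 | 6.6 | 70.6 |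
| alder | 1.00 | 23.2 | 68.9 |
| alder | 3.00 | 11.1 | 60.3 |
| alder | 5.00 | 19.2 | 33.8 |
| alder | 8.00 | 12.5 | 16.7 |

(scatter of a reading: 1 percentage point)

1. amount of E at the end, in percent of the Q charged for north-west, south-east, east, south, north-east, in this order
2. the shape of the row from first to last (falls all the way / hardly changes / rises, then falls / rises all the way / falls, then rises)

- "hardly changes" means that all values lie within two and a half points (for a concentration: within two and a half percent of the largest)

Q falls by a fraction per portion, a pseudo-first-order pattern, so I fold charge and portions into one burn number: the natural logarithm of the fall of Q per portion, which alder gives as 0.597 from the 3 portions in by 8.00 h. I take a flask's burn number to be this value times its charge over alder's, and r, the chance that a molecule of Q passes a portion untouched, to be the exponential of minus that number. One route to E at the end, the one I reckon with, has a molecule pass each earlier portion and then be taken by the last; E made from earlier portions can also stand at the end, but I leave it out of this estimate. The chance of that route peaks at r = 0.750, which is a charge of 2.60 mM.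

Is one number enough? Cedar's own burn number is 0.116, lower than the 0.144 scaled from alder, so the scaling is rough. The number places the peak but gives no height, and for that I need a second reading: alder at 3.00 h keeps 0.280 of the Q lost as E. Counting the last portion's E and nothing earlier, I reckon 0.876 for r in north-west, which gives 2.33%; then 0.759 gives 2.95% in south-east, and 0.576 gives 2.26% in east, 0.331 gives 0.680% in south, and 0.110 gives 0.0329% in north-east.

The forecast says 3.5%, 4.8%, 4.2%, 2%, 0.6%, so rises, then falls, on the grounds that “Low Z makes little E; high Z exhausts Q early, so E decays away.” My south-east figure stands lower than its 4.8%, but the shape is the same.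

The flasks give 3.67%, 7.01%, 5.64%, 1.21%, 0.327%, so rises, then falls, with south-east highest.

    Q + Z → X + E (k = 0.380 /M/min)
    Q + X → E + X, rate k2*[X]*[Q] (k = 8.80 /M/min)
    X + L → G (k = 0.220 /M/min)
    X + Q → D (k = 0.0910 /M/min)
    E → J (k = 0.00910 /min)

In north-west at 12.0 h, E is made more slowly than it is used up, at 0.188 of that rate, each step taken net. The burn number, taken over the 4 portions, leaves 33.1% of the Q in south-east, where the flask holds 31.7% at the end. For north-west it leaves 58.8%, where the flask holds 63.7%.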